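The meeting opened on late times, where the noon run stands at 30.1% of target after 12.0 min.

| setting | dusk | noon | autumn | spring | west | south | north-west | south-west | south-east |
|---|---|---|---|---|---|---|---|---|---|
| starting material | 0.020 M | 0.010 M | 0.040 M | 0.020 M | 0.020 M | 0.020 M | 0.020 M | 0.020 M | 0.020 M |
| first nucleophile | 10 mM | 10 mM | 10 mM | 10 mM | 10.0 mM (fed, over 8.0 min) | 10.0 mM | 10.0 mM (fed, over 8.0 min) | 10.0 mM | 10.0 mM |
| second nucleophile | 0.030 M | 0.030 M | 0.030 M | 0.030 M | 0.0300 M | 0.0300 M (fed, over 8.0 min) | 0.0300 M | 0.0300 M | 0.0300 M |
| capture agent | 2 mM | 2 mM | 2 mM | 3 mM | 2.00 mM | 2.00 mM | 2.00 mM | 2.00 mM | 2.00 mM |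
| protic impurity | 0.40 mM | 0.40 mM | 0.40 mM | 0.40 mM | 0.400 mM | 0.400 mM | 0.400 mM | 0.400 mM | 0.400 mM |
| temperature | 10 °C | 25 °C | 10 °C | 25 °C | 25 °C | 25 °C |  | 25 °C |  |
| remark | run made earlier | run made earlier | run made earlier | run made earlier | all else is in the flask from the start; the feed brings no volume worth counting | all else is in the flask from the start; the feed brings no volume worth counting | the addition at −15 °C, then warmed to 25 °C; the feed brings no volume worth counting | everything together at the start | everything together at the start at −15 °C, warmed to 25 °C at 8.0 min |
| time |  |  |  |  | 20 min | 20 min | 20 min | 20 min | 20 min |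

| run | time / min | target / % |
|---|---|---|
| dusk | 3.00 | 2.8 |
| dusk | 8.00 | 8.7 |
| dusk | 15.0 | 15.2 |
| dusk | 20.0 | 16.0 |
| dusk | 30.0 | 20.8 |
| dusk | 40.0 | 22.9 |
| noon | 0.833 | 2.6 |
| noon | 2.50 | 13.1 |
| noon | 4.00 | 15.2 |
| noon | 6.00 | 21.6 |
| noon | 10.0 | 26.8 |
| noon | 12.0 | 30.1 |
| autumn | 2.00 | 2.6 |
| autumn | 3.00 | 3.4 |
| autumn | 5.00 | 3.6 |
| autumn | 8.00 | 8.3 |
| autumn | 15.0 | 10.2 |
| autumn | 25.0 | 16.7 |
| spring | 1.00 | 5.8 |
| spring | 3.00 | 10.4 |
| spring | 6.00 | 21.1 |
| spring | 8.00 | 23.7 |
| spring | 12.0 | 27.0 |

(scatter of a reading: 1 percentage point)

- the flask that comes out highest in amount of target, in percent of the starting material charged, or "all alike" when all lie within 1.5 percentage points (west / south / north-west / south-west / south-east / all alike)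
- target at the end, in percent of the starting material charged, west
- target at the end, in percent of the starting material charged, south
- target at the end, in percent of the starting material charged, north-west
- target at the end, in percent of the starting material charged, south-west
- target at the end, in percent of the starting material charged, south-east

- the numbers in the tables scatter with a standard deviation of 1 percentage point

The kineticist said that this reading is 3.01 mM of target, about a third of the first nucleophile charged in noon. She proposed that second nucleophile competes with first nucleophile for the charge.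

The chair then asked for one number. The kineticist took the odds in noon, target against the rest of the charge in whatever form, as 0.431. The nucleophile ratio in noon, first over second, is 0.333. Dividing gives 1.29, the selectivity factor, odds of target per unit of nucleophile ratio. By this definition, unreacted starting material counts in the rest. The factor is a reading and carries the scatter of 1 point.

The process chemist treated the feed as a correction to the batch. A fed nucleophile climbs evenly over 8.0 min. Before any consumption, its mean over 20 min is therefore 0.800 of its charge. Feeding first nucleophile in west multiplies the ratio by this factor, and feeding second nucleophile in south divides it.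

The meeting's own odds are 0.344 for west and 0.538 for south. Those give 25.6% of target in west and 35.0% in south. The meeting gave south-west the noon odds, which gives 30.1%, although south-west holds twice the starting material of noon and runs to 20 min. Of these flasks the meeting backed south. It made no reckoning for the cold flasks.

The forecast differs. It names south-west as highest, with west 31%, south 31%, north-west 28%, south-west 34% and south-east 28%. Of the fed second nucleophile it says “the intermediate may wait and be partly captured”.

    starting material ⇌ open intermediate (K = 0.00530, k = 0.00470 s⁻¹, Ea = 87.0 kJ mol⁻¹, ΔH = −38.0 kJ mol⁻¹)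
    first nucleophile + open intermediate → target (k = 35.0 L mol⁻¹ s⁻¹, Ea = 52.0 kJ mol⁻¹)
    second nucleophile + open intermediate → other capture product (k = 18.0 L mol⁻¹ s⁻¹, Ea = 39.0 kJ mol⁻¹)
    open intermediate + capture agent → trapped intermediate (k = 1.20 L mol⁻¹ s⁻¹, Ea = 37.0 kJ mol⁻¹)
    second nucleophile + protic impurity → quenched reagent (k = 19.0 L mol⁻¹ s⁻¹, Ea = 39.0 kJ mol⁻¹)
    (constants at 25 °C)

The highest flask is south, at 36.4%, with west 24.2%, north-west 26.9%, south-west 30.9% and south-east 26.9%. At 20.0 min, south holds 49.4% of other capture product and west holds 63.9%. For the neighbour of west charged with 0.040 M of first nucleophile, 1.29 and 0.800 give odds of 1.38, or 57.9% of target. That neighbour stands at 53.3% of target, with 42.8% of other capture product.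

Readings and results stem from a simulated flask for substances that don't exist; the scatter is artificial.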